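## Retrosynthetic overview

1. Ester C–O bond: the carboxylate of the diketo acid opens (S)-glycidyl acetate at its terminal carbon. The glycerol stereocentre comes from (R)-glycidol.
2. Ring C2–CH2 and C1–CH3 bonds: one-pot conjugate addition of a masked 3-oxobutyl Grignard reagent to a cyclohexenyl ketone, then C-methylation of the enolate. This sets both ring stereocentres.
3. Ring C1–C(=O) bond: a 3,3-dimethylcyclohexenyl anion is acylated by (R)-5-methyloxepan-2-one.
4. The lactone comes from 4-methylcyclohexanone by an enantiotopic-group-selective Baeyer–Villiger oxidation (side-chain stereocentre). The vinyl anion comes from 3-methylanisole by Birch reduction, conjugate methylation/triflation and stannylation.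
5. Ring order: the only carbocycle is the anisole ring, dearomatised in step 1 and carried through. No ring-forming step is needed.

Assumption: ring carbon C1 bears the methyl and acyl groups and C2 the oxobutyl chain; the target is read from the SMILES as (1R,2S) in the ring, 3R in the hexanoate chain and 2R in the glycerol unit.

## Route

Step 1
Reactants: 1 3-methylanisole
Product: 3 3-methylcyclohex-2-en-1-one, via 1-methoxy-5-methylcyclohexa-1,4-diene 2 (not isolated)
Conditions: Li, NH3(l), t-BuOH, THF, −78 to −33 °C; then 2 M HCl, THF, rt to 50 °C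
Reagents that add atoms: water, O
Why: Birch reduction leaves the methoxy- and methyl-bearing carbons on the two remaining double bonds, and aqueous acid hydrolyses the enol ether and moves the C=C into conjugation (Birch reduction/enol ether hydrolysis; no stereocentre).

Step 2
Reactants: 3 3-methylcyclohex-2-en-1-one
Product: 5 3,3-dimethylcyclohex-1-en-1-yl trifluoromethanesulfonate, via bromomagnesium 3,3-dimethylcyclohex-1-en-1-olate 4 (not isolated)
Conditions: MeMgBr, CuBr·SMe2 (5 mol%), THF, −40 to 0 °C; then PhNTf2, DMPU, 0 °C to rt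
Reagents that add atoms: methylmagnesium bromide, C[Mg]Br; N-phenylbis(trifluoromethanesulfonimide), O=S(=O)(N(c1ccccc1)S(=O)(=O)C(F)(F)F)C(F)(F)F
Why: copper-catalysed 1,4-addition of the methyl Grignard reagent builds the gem-dimethyl carbon and gives the enolate only on the side of that carbon, which PhNTf2 traps as the vinyl triflate (Kharasch-type conjugate addition/enolate triflation; no stereocentre).

Step 3
Reactants: 5 3,3-dimethylcyclohex-1-en-1-yl trifluoromethanesulfonate
Product: 6 (3,3-dimethylcyclohex-1-en-1-yl)trimethylstannane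
Conditions: Me3SnSnMe3, Pd(PPh3)4 (5 mol%), LiCl, THF, 60 °C
Reagents that add atoms: hexamethylditin, C[Sn](C)(C)[Sn](C)(C)C
Why: oxidative addition of zerovalent palladium into the C–OTf bond, transmetalation with the ditin and reductive elimination (Stille-type triflate-to-stannane exchange) turn the vinyl electrophile into a latent vinyl anion without moving the double bond.

Step 4
Reactants: 7 4-methylcyclohexanone
Product: 8 (R)-5-methyloxepan-2-one
Conditions: m-CPBA, Sc(OTf)3 (5 mol%), chiral N,N′-dioxide ligand (6 mol%, antipode that gives R), EtOAc, −20 °C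
Reagents that add atoms: 3-chloroperbenzoic acid, OOC(=O)c1cccc(Cl)c1
Why: catalytic asymmetric Baeyer–Villiger oxidation in which the chiral scandium complex makes one of the two enantiotopic α-carbons of the Criegee adduct migrate, so the mirror plane of the ketone is lost and the methyl-bearing carbon becomes the R stereocentre.

Step 5
Reactants: 6 (3,3-dimethylcyclohex-1-en-1-yl)trimethylstannane; 8 (R)-5-methyloxepan-2-one
Product: 11 (R)-6-[(tert-butyldimethylsilyl)oxy]-1-(3,3-dimethylcyclohex-1-en-1-yl)-4-methylhexan-1-one, via (3,3-dimethylcyclohex-1-en-1-yl)lithium 9 (not isolated), via lithium alkoxide of the ring-opened hydroxy enone 10 (not isolated)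
Conditions: MeLi (1.0 equiv), THF, −78 °C; then 8, −78 to −20 °C; then TBSCl, DMPU, −20 °C to rt
Reagents that add atoms: tert-butyldimethylsilyl chloride, CC(C)(C)[Si](C)(C)Cl
Why: tin–lithium exchange gives the vinyllithium, which adds once to the lactone because the tetrahedral lactolate survives at low temperature (acylation of an organolithium by a lactone), and the alkoxide freed on warming is silylated in the same flask; the existing stereocentre is not touched.

Step 6
Reactants: 11 (R)-6-[(tert-butyldimethylsilyl)oxy]-1-(3,3-dimethylcyclohex-1-en-1-yl)-4-methylhexan-1-one; 12 2-(2-bromoethyl)-2-methyl-1,3-dioxolane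
Product: 15 (R)-6-[(tert-butyldimethylsilyl)oxy]-4-methyl-1-{(1R,2S)-1,3,3-trimethyl-2-[2-(2-methyl-1,3-dioxolan-2-yl)ethyl]cyclohexyl}hexan-1-one, via [2-(2-methyl-1,3-dioxolan-2-yl)ethyl]magnesium bromide 13 (not isolated), via bromomagnesium enolate of the conjugate adduct 14 (not isolated)
Conditions: 12, Mg, THF, 30 °C; then CuBr·SMe2 (5 mol%), (R)-1-[(S)-2-(diphenylphosphino)ferrocenyl]ethyldicyclohexylphosphine or its antipode (6 mol%, the one that gives 2S), t-BuOMe, −78 °C, slow addition of 11; then MeI, DMPU, −78 to 0 °C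
Reagents that add atoms: iodomethane, CI
Why: copper-catalysed asymmetric conjugate addition of the Grignard reagent puts the masked oxobutyl chain on ring C2 with the face fixed by the chiral diphosphine (2S), and the tetrasubstituted magnesium enolate is then C-methylated from the face opposite that chain (1R, methyl trans to the chain), a three-component conjugate addition/enolate alkylation that has not been tested on an enone this hindered.

Step 7
Reactants: 15 (R)-6-[(tert-butyldimethylsilyl)oxy]-4-methyl-1-{(1R,2S)-1,3,3-trimethyl-2-[2-(2-methyl-1,3-dioxolan-2-yl)ethyl]cyclohexyl}hexan-1-one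
Product: 16 (R)-3-methyl-6-oxo-6-[(1R,2S)-1,3,3-trimethyl-2-(3-oxobutyl)cyclohexyl]hexanoic acid
Conditions: CrO3, H2SO4, H2O, acetone, 0 °C to rt
Reagents that add atoms: water, O
Why: in the Jones oxidation the aqueous acid cleaves the silyl ether and the dioxolane while hexavalent chromium oxidises the freed primary alcohol to the acid; the quaternary C1, C2 and the β-methyl carbon have no way to epimerise.

Step 8
Reactants: 17 (R)-glycidol
Product: 18 (S)-glycidyl acetate
Conditions: Ac2O, Et3N, DMAP (cat.), CH2Cl2, 0 °C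
Reagents that add atoms: acetic anhydride, CC(=O)OC(C)=O
Why: DMAP-catalysed O-acetylation of the primary alcohol (nucleophilic acyl substitution) leaves the epoxide and its stereocentre untouched; the descriptor changes from R to S only because the substituent priorities change.

Step 9
Reactants: 16 (R)-3-methyl-6-oxo-6-[(1R,2S)-1,3,3-trimethyl-2-(3-oxobutyl)cyclohexyl]hexanoic acid; 18 (S)-glycidyl acetate
Product: 19 (R)-3-acetoxy-2-hydroxypropyl (R)-3-methyl-6-oxo-6-[(1R,2S)-1,3,3-trimethyl-2-(3-oxobutyl)cyclohexyl]hexanoate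
Conditions: Co(salen)(OAc) (trivalent cobalt; salen = N,N′-bis(3,5-di-tert-butylsalicylidene)cyclohexane-1,2-diamine dianion, antipode matched to 18; 5 mol%), i-Pr2NEt, t-BuOMe, rt
Reagents that add atoms: none
Why: the cobalt-activated terminal epoxide is opened by the carboxylate at its unsubstituted carbon (SN2 epoxide ring opening by a carboxylic acid), so the 1,3-diacylglycerol forms with the secondary hydroxyl free and the epoxide stereocentre retained, now with descriptor R.

## Compound list

1 | 3-methylanisole (1-methoxy-3-methylbenzene) | COc1cccc(C)c1 | starting material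
2 | 1-methoxy-5-methylcyclohexa-1,4-diene | COC1=CCC=C(C)C1 | intermediate
3 | 3-methylcyclohex-2-en-1-one | CC1=CC(=O)CCC1 | intermediate
4 | bromomagnesium 3,3-dimethylcyclohex-1-en-1-olate | CC1(C)CCCC(O[Mg]Br)=C1 | intermediate
5 | 3,3-dimethylcyclohex-1-en-1-yl trifluoromethanesulfonate | CC1(C)CCCC(OS(=O)(=O)C(F)(F)F)=C1 | intermediate
6 | (3,3-dimethylcyclohex-1-en-1-yl)trimethylstannane | CC1(C)CCCC([Sn](C)(C)C)=C1 | intermediate
7 | 4-methylcyclohexanone | CC1CCC(=O)CC1 | starting material
8 | (R)-5-methyloxepan-2-one | O=C1CC[C@@H](C)CCO1 | intermediate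
9 | (3,3-dimethylcyclohex-1-en-1-yl)lithium | [Li]C1=CC(C)(C)CCC1 | intermediate
10 | lithium (R)-6-(3,3-dimethylcyclohex-1-en-1-yl)-3-methyl-6-oxohexan-1-olate | CC1(C)CCCC(=C1)C(=O)CC[C@@H](C)CC[O-].[Li+] | intermediate
11 | (R)-6-[(tert-butyldimethylsilyl)oxy]-1-(3,3-dimethylcyclohex-1-en-1-yl)-4-methylhexan-1-one | CC1(C)CCCC(=C1)C(=O)CC[C@@H](C)CCO[Si](C)(C)C(C)(C)C | intermediate
12 | 2-(2-bromoethyl)-2-methyl-1,3-dioxolane | CC1(CCBr)OCCO1 | starting material
13 | [2-(2-methyl-1,3-dioxolan-2-yl)ethyl]magnesium bromide | CC1(CC[Mg]Br)OCCO1 | intermediate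
14 | bromomagnesium (R)-6-[(tert-butyldimethylsilyl)oxy]-1-{(S)-3,3-dimethyl-2-[2-(2-methyl-1,3-dioxolan-2-yl)ethyl]cyclohexylidene}-4-methylhexan-1-olate | CC1(CC[C@H]2C(C)(C)CCCC2=C(O[Mg]Br)CC[C@@H](C)CCO[Si](C)(C)C(C)(C)C)OCCO1 | intermediate
15 | (R)-6-[(tert-butyldimethylsilyl)oxy]-4-methyl-1-{(1R,2S)-1,3,3-trimethyl-2-[2-(2-methyl-1,3-dioxolan-2-yl)ethyl]cyclohexyl}hexan-1-one | CC1(CC[C@H]2C(C)(C)CCC[C@@]2(C)C(=O)CC[C@@H](C)CCO[Si](C)(C)C(C)(C)C)OCCO1 | intermediate
16 | (R)-3-methyl-6-oxo-6-[(1R,2S)-1,3,3-trimethyl-2-(3-oxobutyl)cyclohexyl]hexanoic acid | CC(=O)CC[C@H]1C(C)(C)CCC[C@@]1(C)C(=O)CC[C@@H](C)CC(=O)O | intermediate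
17 | (R)-glycidol [(R)-oxiran-2-ylmethanol] | OC[C@@H]1CO1 | starting material
18 | (S)-glycidyl acetate [(S)-oxiran-2-ylmethyl acetate] | CC(=O)OC[C@@H]1CO1 | intermediate
19 | (R)-3-acetoxy-2-hydroxypropyl (R)-3-methyl-6-oxo-6-[(1R,2S)-1,3,3-trimethyl-2-(3-oxobutyl)cyclohexyl]hexanoate | CC(=O)CC[C@H]1C(C)(C)CCC[C@@]1(C)C(=O)CC[C@@H](C)CC(=O)OC[C@H](O)COC(C)=O | target

## Step count and risks

Total: 9 steps. Longest linear sequence: 7 steps (1, 2, 3, 5, 6, 7, 9). Steps 4 and 8 are side branches.

**Step 6 (most likely to fail).** The enone is α-branched and its β-carbon sits next to a quaternary carbon. Catalyst control of the face may therefore be poor, and the hindered enolate may methylate sluggishly or equilibrate. Because the side-chain stereocentre is already fixed, a wrong ring configuration shows up as a diastereomer that is hard to separate.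

Fallback, setting out from 11 and coming back at 16: the face is fixed by a covalently bound auxiliary instead of a catalyst. Condense 11 with (R)-2-methylpropane-2-sulfinamide (Ti(OEt)4, THF, 65 °C) to the N-sulfinyl azadiene (R)-N-[(R)-6-[(tert-butyldimethylsilyl)oxy]-1-(3,3-dimethylcyclohex-1-en-1-yl)-4-methylhexylidene]-2-methylpropane-2-sulfinamide F1. Add the magnesium cuprate made from 13 and CuI (THF, −78 °C) in a sulfinyl-directed 1,4-addition and methylate the resulting aza-enolate with MeI, anti to the new chain, to give (R)-N-[(R)-6-[(tert-butyldimethylsilyl)oxy]-4-methyl-1-{(1R,2S)-1,3,3-trimethyl-2-[2-(2-methyl-1,3-dioxolan-2-yl)ethyl]cyclohexyl}hexylidene]-2-methylpropane-2-sulfinamide F2. The auxiliary antipode is the one that gives the 1R,2S ring (shown as R at sulfur). Oxidation as in step 7 (CrO3, H2SO4, H2O, acetone) hydrolyses the imine together with the silyl ether and the ketal and gives 16.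

**Step 4.** The catalytic Baeyer–Villiger desymmetrisation of a 4-alkylcyclohexanone may stop near 85–90% ee, and the oily lactone cannot be enriched by crystallisation.

Fallback, setting out from 7 and coming back at 8: the symmetry is broken by enantioselective deprotonation instead of oxygen insertion. Treat 7 with lithium bis[(R)-1-phenylethyl]amide or its antipode (the one that gives R) in the presence of Me3SiCl (THF, −78 °C) to obtain (R)-trimethyl[(4-methylcyclohex-1-en-1-yl)oxy]silane F3. Ozonolysis (O3, CH2Cl2/MeOH, −78 °C) with NaBH4 work-up gives (R)-6-hydroxy-4-methylhexanoic acid F4. Lactonisation (2,4,6-trichlorobenzoyl chloride, Et3N, then DMAP, toluene, high dilution) gives 8.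

**Step 9.** Opening of the glycidyl ester by a valuable acid may be slow, and the 1,3-diacylglycerol may isomerise by acyl migration to the 1,2-isomer.

Fallback, setting out from 16 and coming back at 19: the acid is joined to a preformed protected glycerol by acylation instead of epoxide opening. Esterify 16 with (S)-(2,2-dimethyl-1,3-dioxolan-4-yl)methanol (DCC, DMAP, CH2Cl2) to [(R)-2,2-dimethyl-1,3-dioxolan-4-yl]methyl (R)-3-methyl-6-oxo-6-[(1R,2S)-1,3,3-trimethyl-2-(3-oxobutyl)cyclohexyl]hexanoate F5. Remove the acetonide (80% aq. AcOH, 40 °C) to give (R)-2,3-dihydroxypropyl (R)-3-methyl-6-oxo-6-[(1R,2S)-1,3,3-trimethyl-2-(3-oxobutyl)cyclohexyl]hexanoate F6. Acetylate the primary hydroxyl selectively (AcCl, 2,4,6-collidine, CH2Cl2, −78 °C) to reach 19.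

## Further compounds

F1 | step 6 | (R)-N-[(R)-6-[(tert-butyldimethylsilyl)oxy]-1-(3,3-dimethylcyclohex-1-en-1-yl)-4-methylhexylidene]-2-methylpropane-2-sulfinamide | CC1(C)CCCC(=C1)C(CC[C@@H](C)CCO[Si](C)(C)C(C)(C)C)=N[S@](=O)C(C)(C)C
F2 | step 6 | (R)-N-[(R)-6-[(tert-butyldimethylsilyl)oxy]-4-methyl-1-{(1R,2S)-1,3,3-trimethyl-2-[2-(2-methyl-1,3-dioxolan-2-yl)ethyl]cyclohexyl}hexylidene]-2-methylpropane-2-sulfinamide | CC1(CC[C@H]2C(C)(C)CCC[C@@]2(C)C(CC[C@@H](C)CCO[Si](C)(C)C(C)(C)C)=N[S@](=O)C(C)(C)C)OCCO1
F3 | step 4 | (R)-trimethyl[(4-methylcyclohex-1-en-1-yl)oxy]silane | C[Si](C)(C)OC1=CC[C@H](C)CC1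
F4 | step 4 | (R)-6-hydroxy-4-methylhexanoic acid | OC(=O)CC[C@@H](C)CCO
F5 | step 9 | [(R)-2,2-dimethyl-1,3-dioxolan-4-yl]methyl (R)-3-methyl-6-oxo-6-[(1R,2S)-1,3,3-trimethyl-2-(3-oxobutyl)cyclohexyl]hexanoate | CC(=O)CC[C@H]1C(C)(C)CCC[C@@]1(C)C(=O)CC[C@@H](C)CC(=O)OC[C@H]2COC(C)(C)O2
F6 | step 9 | (R)-2,3-dihydroxypropyl (R)-3-methyl-6-oxo-6-[(1R,2S)-1,3,3-trimethyl-2-(3-oxobutyl)cyclohexyl]hexanoate | CC(=O)CC[C@H]1C(C)(C)CCC[C@@]1(C)C(=O)CC[C@@H](C)CC(=O)OC[C@H](O)CO
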